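**Retrosynthetic overview**

- The route rests on ring A of the flavone (C4a, C5, C6, C7, C8, C8a) with its C4 acyl carbon: an acylphloroglucinol in which the oxygen-bearing C5, C7 and C8a alternate with C4a, C6(OMe) and C8(OMe), mirror-symmetric about the C7–C4a axis until ring C is closed.
- Target ⇒ bis-benzyl ether (hydrogenolysis) ⇒ ring C opened at O1–C2 and C2–C3 (Allan–Robinson) into the ω-methoxy ketone of ring A and the anhydride of the ring B acid.
- Ring A ⇒ C4a–C8a Claisen disconnection to an open-chain C8 triketo ester, assembled from methyl methoxyacetate by self-Claisen condensation, dianion acetylation and trianion methoxyacetylation.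
- Ring B acid ⇒ isovanillin (benzylation, Baeyer–Villiger oxidation, benzylation, Vilsmeier–Haack formylation, Pinnick oxidation).
- Ring order: ring A is built, ring B is carried in from isovanillin, ring C is closed last.

Key step: step 4

Remark: the three open-chain keto esters are handled as mixtures of epimers and keto–enol tautomers (the target has no stereocentre), and the crude Allan–Robinson product is treated as the 7-O-aroyl ester of the flavone, any 5,7-diester being cleaved by the same hydrolysis.

**Route**

Step 1
Reactants: 1 methyl methoxyacetate (2 equiv)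
Product: 2 methyl 2,4-dimethoxy-3-oxobutanoate (racemic)
Conditions: NaH (0.55 equiv per ester), THF, reflux; then aq. HCl, 0 °C
Reagents that add atoms: none
Why: Claisen self-condensation, in which the sodium enolate of one ester acylates a second molecule and deprotonation of the β-keto ester product drives the equilibrium; the single stereocentre is epimerisable and later becomes sp2.

Step 2
Reactants: 2 methyl 2,4-dimethoxy-3-oxobutanoate; 3 N-methoxy-N-methylacetamide
Product: 5 methyl 2,4-dimethoxy-3,5-dioxohexanoate, via dilithium dienolate 4 (not isolated)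
Conditions: LiN(i-Pr)2 (2.2 equiv), THF, −78 to 0 °C; then 3, −78 to 0 °C; cold aq. HCl (pH 4)
Reagents that add atoms: none
Why: γ-acylation of a β-keto ester dianion with a Weinreb amide, in which the more basic terminal α-methoxy carbanion of 4 adds to 3 and the chelated tetrahedral adduct persists until work-up, so that neither over-addition nor quenching by the more acidic product should occur; both methoxy-bearing stereocentres are epimerisable and end as sp2 carbons of ring A.

Step 3
Reactants: 5 methyl 2,4-dimethoxy-3,5-dioxohexanoate; 6 N,2-dimethoxy-N-methylacetamide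
Product: 8 methyl 2,4,8-trimethoxy-3,5,7-trioxooctanoate, via trilithium trienolate 7 (not isolated)
Conditions: LiN(i-Pr)2 (3.3 equiv), THF, −78 to 0 °C; then 6, −78 to 0 °C; cold aq. HCl (pH 4–5); crude used at once
Reagents that add atoms: none
Why: terminal acylation of a 3,5-diketo ester trianion, in which the third equivalent of base can only remove a methyl proton once both doubly activated methines are deprotonated, and this most basic carbanion of 7 attacks the chelating α-methoxy Weinreb amide, whose stable adduct releases the triketone only on work-up.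

Step 4
Reactants: 8 methyl 2,4,8-trimethoxy-3,5,7-trioxooctanoate
Product: 9 2-methoxy-1-(2,4,6-trihydroxy-3,5-dimethoxyphenyl)ethan-1-one
Conditions: Mg(OMe)2 (5 equiv), MeOH, N2, rt to reflux; then cold 1 M HCl
Reagents that add atoms: none
Why: Mg(OMe)2 converts 8 into magnesium enolate chelates, the carbanion at chain C6 (the methylene between the C5 and C7 ketones, the future C4a) adds to the C1 ester carbonyl (the future C8a), methoxide leaves, and the 2-acylcyclohexane-1,3,5-trione so formed enolises three times to the aromatic ketone 9. The closest known reaction is the biomimetic Claisen cyclisation of 3,5,7-triketo esters, and of the related 6-acylmethyl-4-hydroxy-2-pyranones, to acylphloroglucinols under magnesium methoxide. Ring A closes in a 6-exo-trig mode at the ester carbonyl, with the side-chain ketone of the enolate outside the new ring. No stereocentre is formed, since the epimerisable chain carbons C2 and C4 become the sp2 carbons C8 and C6 of the flavone and the epimer mixture converges. The step needs Claisen closure over aldol closure and over O-acylation to a pyranone: C2 carries a methoxy group, so its aldol addition to the C7 ketone would give a quaternary carbon that cannot aromatise and should revert, the C8 methoxymethylene is only singly activated and is not deprotonated by methoxide, and magnesium chelation folds the chain, ties up the enolate oxygens and activates the α-methoxy ester. Because 9 has a mirror plane through the acyl-bearing carbon and the para carbon, a single product should result and either ortho hydroxyl can later become O1.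

Step 5
Reactants: 10 isovanillin (3-hydroxy-4-methoxybenzaldehyde)
Product: 11 3-(benzyloxy)-4-methoxybenzaldehyde
Conditions: BnBr, K2CO3, DMF, 60 °C
Reagents that add atoms: benzyl bromide, BrCc1ccccc1
Why: Williamson ether synthesis on the phenoxide, masking the oxygen that becomes the 4'-OH and keeping the free phenol out of the peracid step.

Step 6
Reactants: 11 3-(benzyloxy)-4-methoxybenzaldehyde
Product: 13 3-(benzyloxy)-4-methoxyphenol, via aryl formate 12 (not isolated)
Conditions: mCPBA, CH2Cl2, rt; aq. NaHCO3 wash; then K2CO3 (cat.), MeOH, rt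
Reagents that add atoms: 3-chloroperoxybenzoic acid, O=C(OO)c1cccc(Cl)c1
Why: Baeyer–Villiger oxidation, in which the electron-rich aryl group para to the methoxy group migrates in preference to hydride to give formate 12, which mild methanolysis cleaves to the phenol.

Step 7
Reactants: 13 3-(benzyloxy)-4-methoxyphenol
Product: 14 2,4-bis(benzyloxy)-1-methoxybenzene
Conditions: BnBr, K2CO3, DMF, 60 °C
Reagents that add atoms: benzyl bromide, BrCc1ccccc1
Why: Williamson ether synthesis, protecting the oxygen that becomes the 2'-OH as a second hydrogenolysable benzyl ether.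

Step 8
Reactants: 14 2,4-bis(benzyloxy)-1-methoxybenzene
Product: 16 2,4-bis(benzyloxy)-5-methoxybenzaldehyde, via aryl iminium chloride 15 (not isolated)
Conditions: POCl3, DMF, 0 to 70 °C; then aq. NaOAc
Reagents that add atoms: N,N-dimethylformamide, CN(C)C=O; water, O
Why: Vilsmeier–Haack formylation, in which the chloroiminium ion attacks C5, the only position para to one benzyloxy group and ortho to the other (the site between the two benzyloxy groups is hindered and C6 is activated by the methoxy group alone), as in the formylation of 1,2,4-trialkoxybenzenes, and hydrolysis of 15 releases the aldehyde.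

Step 9
Reactants: 16 2,4-bis(benzyloxy)-5-methoxybenzaldehyde
Product: 17 2,4-bis(benzyloxy)-5-methoxybenzoic acid
Conditions: NaClO2, NaH2PO4, 2-methyl-2-butene, t-BuOH–THF–H2O, rt
Reagents that add atoms: sodium chlorite, [Na+].[O-]Cl=O
Why: Pinnick oxidation, in which chlorous acid converts the aldehyde into the acid without touching the benzyl ethers, while 2-methyl-2-butene scavenges hypochlorous acid and so protects the electron-rich ring from chlorination.

Step 10
Reactants: 17 2,4-bis(benzyloxy)-5-methoxybenzoic acid (2 equiv)
Product: 18 2,4-bis(benzyloxy)-5-methoxybenzoic anhydride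
Conditions: DCC (0.5 equiv), CH2Cl2, 0 °C to rt
Reagents that add atoms: none
Why: carbodiimide dehydration, in which the O-acylisourea of one acid molecule is attacked by a second carboxylate to give the symmetrical anhydride and insoluble dicyclohexylurea under conditions that leave the benzyl ethers intact.

Step 11
Reactants: 9 2-methoxy-1-(2,4,6-trihydroxy-3,5-dimethoxyphenyl)ethan-1-one; 18 2,4-bis(benzyloxy)-5-methoxybenzoic anhydride
Product: 20 2-[2,4-bis(benzyloxy)-5-methoxyphenyl]-5,7-dihydroxy-3,6,8-trimethoxy-4H-chromen-4-one, via 7-O-aroyl flavone ester 19 (not isolated)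
Conditions: 18 (4 equiv), Et3N, sealed tube, 160 °C; then KOH, MeOH–H2O, reflux; then dil. HCl
Reagents that add atoms: none
Why: Allan–Robinson flavone synthesis, in which aroylation of the ketone, acyl transfer to the α-methoxy methylene carbon and cyclodehydration of the resulting 1,3-diketone onto an ortho hydroxyl form the C2–C3 and O1–C2 bonds of ring C, the symmetry of 9 making both ortho hydroxyls equivalent, the ω-methoxy group ending as the 3-OMe, and alkaline hydrolysis cleaving the aryl ester of 19 to free the 7-OH.

Step 12
Reactants: 20 2-[2,4-bis(benzyloxy)-5-methoxyphenyl]-5,7-dihydroxy-3,6,8-trimethoxy-4H-chromen-4-one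
Product: 21 5,7,2',4'-tetrahydroxy-3,6,8,5'-tetramethoxyflavone (2-(2,4-dihydroxy-5-methoxyphenyl)-5,7-dihydroxy-3,6,8-trimethoxy-4H-chromen-4-one)
Conditions: H2 (1 atm), 10% Pd/C, EtOAc–MeOH, rt
Reagents that add atoms: none
Why: catalytic hydrogenolysis of the two benzyl aryl ethers over palladium on carbon, conditions under which the aryl methyl ethers and the tetrasubstituted C2=C3 bond of the chromenone (a vinylogous ester) should remain untouched.

**Compound list**

1 | methyl methoxyacetate | COCC(=O)OC | starting material
2 | methyl 2,4-dimethoxy-3-oxobutanoate (racemic, keto–enol mixture) | COCC(=O)C(OC)C(=O)OC | intermediate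
3 | N-methoxy-N-methylacetamide | CC(=O)N(C)OC | starting material
4 | dilithium dienolate of methyl 2,4-dimethoxy-3-oxobutanoate | [Li+].[Li+].COC=C([O-])C(OC)=C([O-])OC | intermediate
5 | methyl 2,4-dimethoxy-3,5-dioxohexanoate (epimers and enol forms) | CC(=O)C(OC)C(=O)C(OC)C(=O)OC | intermediate
6 | N,2-dimethoxy-N-methylacetamide | COCC(=O)N(C)OC | starting material
7 | trilithium trienolate of methyl 2,4-dimethoxy-3,5-dioxohexanoate | [Li+].[Li+].[Li+].C=C([O-])C(OC)=C([O-])C(OC)=C([O-])OC | intermediate
8 | methyl 2,4,8-trimethoxy-3,5,7-trioxooctanoate (epimers and enol forms) | COCC(=O)CC(=O)C(OC)C(=O)C(OC)C(=O)OC | intermediate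
9 | 2-methoxy-1-(2,4,6-trihydroxy-3,5-dimethoxyphenyl)ethan-1-one | COCC(=O)c1c(O)c(OC)c(O)c(OC)c1O | intermediate
10 | isovanillin (3-hydroxy-4-methoxybenzaldehyde) | COc1ccc(C=O)cc1O | starting material
11 | 3-(benzyloxy)-4-methoxybenzaldehyde | COc1ccc(C=O)cc1OCc1ccccc1 | intermediate
12 | 3-(benzyloxy)-4-methoxyphenyl formate | COc1ccc(OC=O)cc1OCc1ccccc1 | intermediate
13 | 3-(benzyloxy)-4-methoxyphenol | COc1ccc(O)cc1OCc1ccccc1 | intermediate
14 | 2,4-bis(benzyloxy)-1-methoxybenzene | COc1ccc(OCc2ccccc2)cc1OCc1ccccc1 | intermediate
15 | N-[2,4-bis(benzyloxy)-5-methoxybenzylidene]-N-methylmethanaminium chloride | C[N+](C)=Cc1cc(OC)c(OCc2ccccc2)cc1OCc1ccccc1.[Cl-] | intermediate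
16 | 2,4-bis(benzyloxy)-5-methoxybenzaldehyde | COc1cc(C=O)c(OCc2ccccc2)cc1OCc1ccccc1 | intermediate
17 | 2,4-bis(benzyloxy)-5-methoxybenzoic acid | COc1cc(C(=O)O)c(OCc2ccccc2)cc1OCc1ccccc1 | intermediate
18 | 2,4-bis(benzyloxy)-5-methoxybenzoic anhydride | COc1cc(C(=O)OC(=O)c2cc(OC)c(OCc3ccccc3)cc2OCc2ccccc2)c(OCc2ccccc2)cc1OCc1ccccc1 | intermediate
19 | 2-[2,4-bis(benzyloxy)-5-methoxyphenyl]-5-hydroxy-3,6,8-trimethoxy-4-oxo-4H-chromen-7-yl 2,4-bis(benzyloxy)-5-methoxybenzoate | COc1cc(-c2oc3c(OC)c(OC(=O)c4cc(OC)c(OCc5ccccc5)cc4OCc4ccccc4)c(OC)c(O)c3c(=O)c2OC)c(OCc2ccccc2)cc1OCc1ccccc1 | intermediate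
20 | 2-[2,4-bis(benzyloxy)-5-methoxyphenyl]-5,7-dihydroxy-3,6,8-trimethoxy-4H-chromen-4-one | COc1cc(-c2oc3c(OC)c(O)c(OC)c(O)c3c(=O)c2OC)c(OCc2ccccc2)cc1OCc1ccccc1 | intermediate
21 | 5,7,2',4'-tetrahydroxy-3,6,8,5'-tetramethoxyflavone | COc1cc(-c2oc3c(OC)c(O)c(OC)c(O)c3c(=O)c2OC)c(O)cc1O | target

**Step count**

Total: 12 steps. Longest linear sequence: 8 steps (isovanillin 10 to target 21, steps 5–12); the ring A branch is 6 steps (steps 1–4, 11, 12).

**Steps most likely to fail**

1. Step 4 (Claisen closure of ring A). The free triketo ester may be consumed by retro-Claisen methanolysis, by lactonisation or pyranone formation during its isolation, or by closure in the wrong sense before the magnesium chelate has organised the chain. Fallback, setting out from 5 and coming back at 9: 5 is lactonised with DBU in refluxing toluene to 4-hydroxy-3,5-dimethoxy-6-methyl-2H-pyran-2-one F1. The dianion of F1 (LiN(i-Pr)2, 2.2 equiv, THF, −78 °C; hydroxyl and 6-methyl deprotonated) is acylated at the methyl carbon with Weinreb amide 6 to give 4-hydroxy-3,5-dimethoxy-6-(3-methoxy-2-oxopropyl)-2H-pyran-2-one F2. F2 is a stable surrogate whose enol lactone holds the chain in the folded geometry; heating it with Mg(OMe)2 or KOH in MeOH opens the lactone and brings about the known rearrangement of 6-acylmethyl-4-hydroxy-2-pyranones to acylphloroglucinols, which should give 9. This fallback also bypasses step 3.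

2. Step 3 (trianion acylation). The third deprotonation of the doubly methoxylated diketo ester may stay incomplete, the polylithiated species may aggregate, or the trianion may take a proton from the amide instead of adding to it. Fallback, setting out from 5 and coming back at 8: 5 is silylated with Me3SiCl and Et3N to methyl 2,4-dimethoxy-3,5-bis(trimethylsilyloxy)hexa-2,4-dienoate F3. F3 is deprotonated at the methyl group with LiN(i-Pr)2 and silylated again to 1,2,4-trimethoxy-1,3,5-tris(trimethylsilyloxy)hexa-1,3,5-triene F4. Mukaiyama-type acylation of the terminal carbon of this neutral polyenol ether with methoxyacetyl chloride (CH2Cl2, −78 °C, cat. Me3SiOTf), followed by mild aqueous desilylation, should give 8.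

3. Step 11 (Allan–Robinson closure of ring C). The acyl transfer to carbon may be slowed by the ortho-benzyloxy group of the anhydride and by the methoxy groups flanking the ketone, while the electron-rich ketone decomposes or loses benzyl groups at 160 °C. Fallback, setting out from 17 and 9 and coming back at 20: 17 is converted with oxalyl chloride and catalytic DMF into 2,4-bis(benzyloxy)-5-methoxybenzoyl chloride F5. The lithium polyanion of 9 (LiN(SiMe3)2, 5 equiv, THF, −78 °C) is C-acylated with one equivalent of F5 to give 1-[2,4-bis(benzyloxy)-5-methoxyphenyl]-2-methoxy-3-(2,4,6-trihydroxy-3,5-dimethoxyphenyl)propane-1,3-dione F6, a low-temperature Claisen route to the Baker–Venkataraman diketone. Cyclodehydration of F6 in AcOH with NaOAc at 100 °C should give 20.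

**Further compounds**

F1 | step 4 | 4-hydroxy-3,5-dimethoxy-6-methyl-2H-pyran-2-one | Cc1oc(=O)c(OC)c(O)c1OC
F2 | step 4 | 4-hydroxy-3,5-dimethoxy-6-(3-methoxy-2-oxopropyl)-2H-pyran-2-one | COCC(=O)Cc1oc(=O)c(OC)c(O)c1OC
F3 | step 3 | methyl 2,4-dimethoxy-3,5-bis(trimethylsilyloxy)hexa-2,4-dienoate | CC(O[Si](C)(C)C)=C(OC)C(O[Si](C)(C)C)=C(OC)C(=O)OC
F4 | step 3 | 1,2,4-trimethoxy-1,3,5-tris(trimethylsilyloxy)hexa-1,3,5-triene | C=C(O[Si](C)(C)C)C(OC)=C(O[Si](C)(C)C)C(OC)=C(OC)O[Si](C)(C)C
F5 | step 11 | 2,4-bis(benzyloxy)-5-methoxybenzoyl chloride | COc1cc(C(=O)Cl)c(OCc2ccccc2)cc1OCc1ccccc1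
F6 | step 11 | 1-[2,4-bis(benzyloxy)-5-methoxyphenyl]-2-methoxy-3-(2,4,6-trihydroxy-3,5-dimethoxyphenyl)propane-1,3-dione | COc1cc(C(=O)C(OC)C(=O)c2c(O)c(OC)c(O)c(OC)c2O)c(OCc2ccccc2)cc1OCc1ccccc1
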